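## Analysis of the target

The target 21 is a 20-membered cyclophane in which two benzene rings are joined twice, once through a diaryl ether oxygen and once through an unbranched (CH2)14 chain. Ring A is 1,3,5-substituted (C1A ether oxygen, C3A hydroxyl, C5A chain). Ring B is 1,2,4,6-substituted (C1B ether oxygen, C2B hydroxyl, C4B hydroxyl, C6B chain, with hydrogen on C3B and C5B). There is no stereocentre and no stereogenic double bond, so the problem is one of constitution only. The three free phenols make the compound electron-rich, and ring B, a 1,2,4-trioxygenated arene, is liable to oxidation in base and air, so it should appear late and be unveiled under mild conditions. The hard points are the ether oxygen on C1B, which is flanked by C2B–OH and the C6B chain and is therefore a poor site for Ullmann or SNAr coupling, the entropic cost of the large ring, and the need to tell the two ring A oxygens apart. The strategy rests on the 1,3-relationship of the C2B and C4B hydroxyls: C3B–C4B–C5B can be read as an acetone unit, while C2B, C1B and C6B are the ester carbon, the aryloxy-bearing α-carbon and the chain-bearing ketone carbon of an α-aryloxy β-keto ester. Ring B therefore need not exist when the ether bond and the macrocycle are made, and the ether can be formed at an sp3 carbon.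

## Retrosynthetic reasoning

**21 to 20.** The last bond cut is the O–benzyl bond on C3A. One ring A oxygen must stay masked from the first step so that only the other one closes the macrocycle. A benzyl ether is inert to organozinc, carbenoid, alkoxide and hydroxide chemistry and leaves by neutral hydrogenolysis, which suits the oxidation-prone triphenol.

**20 to 18.** Two ester carbons are added back on C3B and C5B. They are the activating groups of the three-carbon building block and cost nothing to remove, because each sits ortho or para to a ring B hydroxyl. The forward operation is ester hydrolysis followed by protodecarboxylation of the diacid 19.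

**18 to 15 and 16 (key disconnection).** Ring B is cut at C5B–C6B and at C2B–C3B. This is the only cut that splits ring B into a symmetrical 1,3-dinucleophile (16) and a 1,3-dielectrophile (15) while leaving the C1B–O bond and the chain untouched. The gain is that the hindered diaryl ether is never made by aryl coupling and the arene arrives at the correct oxidation level. The forward reaction has to condense one methylene of 16 with the C6B ketone with dehydration (adduct 17), acylate the other methylene with the C2B ester, and aromatise.

**15 to 14.** The macrocycle is opened at O–C1B. In the forward sense a metal carbenoid generated at C1B from diazo compound 14 inserts into the O–H bond of the unhindered ring A phenol. The step is fast and irreversible, which is what a high-dilution ring closure needs, and it forms the ether at an sp3 carbon.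

**14 to 13 to 12.** The diazo group is traced back to the activated methylene of keto ester 13 (diazo transfer). The free phenol of 13 is traced back to the methoxymethyl ether 12, whose acetal is needed only while the chain is built.

**12 to 9 and 10.** The bond between C1B and C6B is cut. Acid 9 supplies C6B and the chain, and Meldrum's acid 10 supplies C1B and C2B through the acyl intermediate 11. This two-carbon homologation gives the methyl keto ester directly and under neutral conditions. Acid 9 comes from ester 8 by saponification.

**8 to 3 and 6.** The C5A–CH2 bond is cut between an sp2 and an sp3 carbon. The forward reaction is a palladium-catalysed coupling of the organozinc 7, made from iodide 3, with bromide 6. Both partners are short to make: 3 from lactone 1 through hydroxy ester 2, and 6 from bromoresorcinol 4 through monobenzyl ether 5. The whole chain is thus delivered in one piece.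

## Alternatives that were turned down

**Alternative 1:** The ring is cut at O–C1A, with ring A held at the cyclohexenone oxidation level.
- Forward key step: the phenoxide of the chloroenone phenol A1 (oxygen on C1B) adds to the chlorine-bearing carbon of the tethered 3-chlorocyclohexenone and chloride leaves. This vinylogous acyl substitution closes the 20-membered ring and gives enone A2, which must then be dehydrogenated to the ring A phenol and freed of two methyl ethers.
- For it: addition–elimination on a vinylogous acid chloride is dependable even for hindered phenoxides and needs no metal. Its key bond construction is better precedented than a [3+3] annulation on a macrocycle, and on that point it is the stronger plan.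
- Against it: the ring-closing event uses the most hindered nucleophile in the molecule, a di-ortho-substituted phenoxide, at high dilution, where hydrolysis and self-condensation of the chloroenone have time to compete. A2 then needs an oxidation in the presence of a very electron-rich trioxygenated ring B. The end-game is a double aryl methyl ether cleavage with a strong Lewis acid.
- Comparison: the chosen route offers in exchange a macrocyclisation at an unhindered oxygen, no oxidation step at all, and a hydrogenolytic and decarboxylative finish.

**Alternative 2:** Ring B is cut at C1B–C6B and C3B–C4B, and the first of these bonds also closes the macrocycle.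
- Forward key step: with a strong base at high dilution the aryloxyacetone unit of the keto enoate A3 adds through C1B to the β-carbon (C6B) of the chain-terminal enoate. The methyl ketone enolate (C3B) then acylates on the ester (C4B) to give the cyclohexane-1,3-dione A4, which needs a dehydrogenation to the resorcinol before debenzylation.
- For it: two rings form in one operation and the precursor A3 is simple to assemble. In convergence it is stronger than the chosen plan.
- Against it: the macrocyclic bond comes from a reversible Michael addition with low effective molarity, so oligomerisation and aldol self-condensation of the ketone compete. Both enolisations must occur with the right regiochemistry. A4 is one dehydrogenation short of the arene, and oxidising an enolisable α-aryloxy dione next to electron-rich ring A invites over-oxidation.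
- Comparison: the chosen route separates the two risks. The macrocycle is closed by an irreversible insertion, and ring B is built with aromatisation already encoded in the ester oxidation level at C2B and the dehydration at C6B.

**Alternative 3:** Ring A is cut at C2A–C3A and C1A–C6A, and ring A and the macrocycle form together.
- Forward key step: heating the cyclobutenone ynol ether A5 opens the cyclobutenone to a vinylketene. This adds across the tethered aryl ethynyl ether, the adduct opens and undergoes 6π-electrocyclisation, and tautomerisation gives the ring B dimethyl ether A6, which needs only demethylation.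
- For it: the polarity of the ynol ether places hydroxyl, aryloxy and alkyl groups in exactly the 1,3,5-pattern of ring A. No redox adjustment is needed, and the reversible opening of the cyclobutenone acts as a reservoir at high dilution. On paper it is the shortest route and is stronger in step economy.
- Against it: it needs an ethynyl ether of a di-ortho-substituted phenol and a long-chain cyclobutenone, both sensitive, to survive prolonged heating. The ketene–alkyne cycloaddition has to occur across a 20-membered ring, where ketene dimerisation and ynol ether polymerisation are likely to win. The final double demethylation is harsh for the triphenol.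
- Comparison: the chosen route uses robust functional groups, steps that each have precedent in their class, and a mild last step.

Key step: step 11

Remark on the chemistry: compound 15 is carried as the racemate because its only stereocentre (C1B) becomes an aromatic carbon in step 11, and methyl esters are used throughout so that methoxide cannot scramble them.

## Route

Step 1
Reactants: 1 15-pentadecanolide
Product: 2 methyl 15-hydroxypentadecanoate
Conditions: MeOH, H2SO4 (cat.), reflux
Reagents that add atoms: methanol, CO
Why: Acid-catalysed transesterification (Fischer-type methanolysis) of the unstrained macrolactone; methanol as solvent drives the ring opening to the hydroxy ester.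

Step 2
Reactants: 2 methyl 15-hydroxypentadecanoate
Product: 3 methyl 15-iodopentadecanoate
Conditions: I2, PPh3, imidazole, CH2Cl2, 0 °C to rt
Reagents that add atoms: iodine, II
Why: Appel-type iodination; the primary alkoxyphosphonium ion is displaced by iodide in an SN2 step and the ester is inert.

Step 3
Reactants: 4 5-bromoresorcinol
Product: 5 3-(benzyloxy)-5-bromophenol
Conditions: BnBr (0.5 equiv), K2CO3, acetone, reflux
Reagents that add atoms: benzyl bromide, BrCc1ccccc1
Why: Williamson etherification; the two hydroxyls are equivalent, so the only issue is statistical, and using the diol in excess should favour the monoether, which is separable from recovered diol and diether.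

Step 4
Reactants: 5 3-(benzyloxy)-5-bromophenol
Product: 6 1-(benzyloxy)-3-bromo-5-(methoxymethoxy)benzene
Conditions: MOMCl, i-Pr2NEt, CH2Cl2, 0 °C to rt
Reagents that add atoms: chloromethyl methyl ether, COCCl
Why: O-alkylation of the phenol to a methoxymethyl acetal, a group that should withstand the organozinc, hydroxide and carbodiimide steps and leave under mild acid without touching the benzyl ether.

Step 5
Reactants: 3 methyl 15-iodopentadecanoate; 6 1-(benzyloxy)-3-bromo-5-(methoxymethoxy)benzene
Product: 8 methyl 15-[3-(benzyloxy)-5-(methoxymethoxy)phenyl]pentadecanoate, via alkylzinc iodide 7 (not isolated)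
Conditions: 3, Zn dust, LiCl, THF, 40 °C; then 6, Pd(OAc)2 (2 mol %), SPhos (4 mol %), THF, 50 °C
Reagents that add atoms: none
Why: Negishi sp3–sp2 coupling; LiCl-assisted zinc insertion into the primary iodide tolerates the ester, and a bulky biarylphosphine on palladium should make reductive elimination faster than β-hydride elimination with the electron-rich aryl bromide.

Step 6
Reactants: 8 methyl 15-[3-(benzyloxy)-5-(methoxymethoxy)phenyl]pentadecanoate
Product: 9 15-[3-(benzyloxy)-5-(methoxymethoxy)phenyl]pentadecanoic acid
Conditions: LiOH, THF/MeOH/H2O, 40 °C; then 1 M HCl to pH 4, 0 °C
Reagents that add atoms: lithium hydroxide, [Li+].[OH-]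
Why: Saponification of an unhindered methyl ester; both ethers are stable to hydroxide, and cold acidification to pH 4 should spare the acetal.

Step 7
Reactants: 9 15-[3-(benzyloxy)-5-(methoxymethoxy)phenyl]pentadecanoic acid; 10 Meldrum's acid
Product: 12 methyl 17-[3-(benzyloxy)-5-(methoxymethoxy)phenyl]-3-oxoheptadecanoate, via acyl Meldrum's acid 11 (not isolated)
Conditions: 10, DCC, DMAP, CH2Cl2, 0 °C to rt; then MeOH, reflux
Reagents that add atoms: methanol, CO
Why: Carbodiimide-mediated C-acylation of Meldrum's acid, then methanolysis through the acylketene with loss of acetone and CO2; this β-keto ester homologation runs under near-neutral conditions that leave both ethers intact.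

Step 8
Reactants: 12 methyl 17-[3-(benzyloxy)-5-(methoxymethoxy)phenyl]-3-oxoheptadecanoate
Product: 13 methyl 17-[3-(benzyloxy)-5-hydroxyphenyl]-3-oxoheptadecanoate
Conditions: conc. HCl (cat.), MeOH, 45 °C
Reagents that add atoms: none
Why: Acid-catalysed acetal cleavage (methanolysis of the methoxymethyl ether); in methanol any transesterification of the methyl ester is degenerate, and the benzyl aryl ether is stable to dilute acid.

Step 9
Reactants: 13 methyl 17-[3-(benzyloxy)-5-hydroxyphenyl]-3-oxoheptadecanoate
Product: 14 methyl 17-[3-(benzyloxy)-5-hydroxyphenyl]-2-diazo-3-oxoheptadecanoate
Conditions: p-ABSA, Et3N, MeCN, 0 °C to rt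
Reagents that add atoms: 4-acetamidobenzenesulfonyl azide, CC(=O)Nc1ccc(cc1)S(=O)(=O)N=[N+]=[N-]
Why: Regitz diazo transfer to the doubly activated methylene; a sulfonyl azide with a tertiary amine reacts with the 1,3-dicarbonyl enolate and should leave the phenol alone.

Step 10
Reactants: 14 methyl 17-[3-(benzyloxy)-5-hydroxyphenyl]-2-diazo-3-oxoheptadecanoate
Product: 15 racemic 20-membered macrocyclic methyl α-aryloxy β-keto ester (ring A benzyl ether)
Conditions: Rh2(OAc)4 (2 mol %), CH2Cl2, reflux, syringe-pump addition of 14 (final 1 mM)
Reagents that add atoms: none
Why: Intramolecular rhodium-carbenoid O–H insertion; the electrophilic carbenoid at C1B is captured by the phenol oxygen (oxonium ylide, then proton shift), forming the O–C1B bond at an sp3 carbon. Slow addition keeps the diazo compound dilute so that closure of the unstrained 20-membered ring should outrun oligomerisation, and O–H insertion is intrinsically much faster than insertion into the chain C–H bonds. The new stereocentre at C1B is formed without control and is erased in step 11.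

Step 11
Reactants: 15 racemic 20-membered macrocyclic methyl α-aryloxy β-keto ester (ring A benzyl ether); 16 dimethyl 1,3-acetonedicarboxylate
Product: 18 ring B 3,5-bis(methoxycarbonyl) derivative of the target as its ring A benzyl ether, via Knoevenagel adduct 17 (not isolated)
Conditions: 16 (3 equiv, in portions), NaOMe (4 equiv), MeOH, reflux; then 1 M HCl
Reagents that add atoms: none
Why: Methoxide deprotonates 16 at a doubly activated methylene; the carbanion adds to the C6B ketone of 15 and water is lost (Knoevenagel), giving adduct 17 with the C5B–C6B bond. The second methylene of the same unit then attacks the C2B methyl ester in a 6-exo-trig Claisen acylation and expels methoxide, forming C2B–C3B and closing ring B as a six-membered carbocycle; the 20-membered ring is already in place and is not involved. The resulting cyclohexenedione carries one hydrogen each on C1B and C3B and tautomerises irreversibly to the resorcinol. The closest known reaction type is the base-mediated aromatising condensation of acetonedicarboxylic esters with 1,3-dicarbonyl compounds, including the self-condensation of such esters, which is itself a Knoevenagel–Claisen pair on a β-keto ester. No stereocentre is created, and the racemic centre at C1B becomes sp2. The step needs one molecule of 16 to use both electrophilic carbons of 15 and needs methoxide not to cleave the C1B–C6B bond by retro-Claisen attack; 15 rests as its stabilised enolate, which shields the ketone from methoxide, and because 16 is symmetric the same arene results whichever carbonyl reacts first. Aromatisation removes the product from all equilibria, and self-condensation of 16 is met by using it in excess and adding it in portions.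

Step 12
Reactants: 18 ring B 3,5-bis(methoxycarbonyl) derivative of the target as its ring A benzyl ether
Product: 20 ring A benzyl ether of the target, via diacid 19 (not isolated)
Conditions: KOH, MeOH/H2O, reflux, argon; then 6 M HCl to pH 1, reflux
Reagents that add atoms: none
Why: Saponification followed by acid-promoted protodecarboxylation; each carboxyl is ortho or para to a ring B hydroxyl, so ipso-protonation and loss of CO2 should occur on heating. The benzyl and diaryl ethers are stable to both media, and argon protects the electron-rich ring in alkali.

Step 13
Reactants: 20 ring A benzyl ether of the target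
Product: 21 CNP0173380.0 (target)
Conditions: H2 (1 atm), 10% Pd/C, EtOAc/MeOH, rt
Reagents that add atoms: none
Why: Heterogeneous hydrogenolysis of the benzyl aryl ether; the diaryl ether, both arenes and the saturated chain should be untouched at ambient pressure.

## Compound list

1 | 15-pentadecanolide (oxacyclohexadecan-2-one) | O=C1CCCCCCCCCCCCCCO1 | starting material
2 | methyl 15-hydroxypentadecanoate | COC(=O)CCCCCCCCCCCCCCO | intermediate
3 | methyl 15-iodopentadecanoate | COC(=O)CCCCCCCCCCCCCCI | intermediate
4 | 5-bromoresorcinol (5-bromobenzene-1,3-diol) | Oc1cc(O)cc(Br)c1 | starting material
5 | 3-(benzyloxy)-5-bromophenol | Oc1cc(Br)cc(OCc2ccccc2)c1 | intermediate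
6 | 1-(benzyloxy)-3-bromo-5-(methoxymethoxy)benzene | COCOc1cc(Br)cc(OCc2ccccc2)c1 | intermediate
7 | (15-methoxy-15-oxopentadecyl)zinc iodide | COC(=O)CCCCCCCCCCCCCC[Zn]I | intermediate
8 | methyl 15-[3-(benzyloxy)-5-(methoxymethoxy)phenyl]pentadecanoate | COC(=O)CCCCCCCCCCCCCCc1cc(OCOC)cc(OCc2ccccc2)c1 | intermediate
9 | 15-[3-(benzyloxy)-5-(methoxymethoxy)phenyl]pentadecanoic acid | OC(=O)CCCCCCCCCCCCCCc1cc(OCOC)cc(OCc2ccccc2)c1 | intermediate
10 | Meldrum's acid (2,2-dimethyl-1,3-dioxane-4,6-dione) | CC1(C)OC(=O)CC(=O)O1 | starting material
11 | 5-{15-[3-(benzyloxy)-5-(methoxymethoxy)phenyl]-1-hydroxypentadecylidene}-2,2-dimethyl-1,3-dioxane-4,6-dione | CC1(C)OC(=O)C(=C(O)CCCCCCCCCCCCCCc2cc(OCOC)cc(OCc3ccccc3)c2)C(=O)O1 | intermediate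
12 | methyl 17-[3-(benzyloxy)-5-(methoxymethoxy)phenyl]-3-oxoheptadecanoate | COC(=O)CC(=O)CCCCCCCCCCCCCCc1cc(OCOC)cc(OCc2ccccc2)c1 | intermediate
13 | methyl 17-[3-(benzyloxy)-5-hydroxyphenyl]-3-oxoheptadecanoate | COC(=O)CC(=O)CCCCCCCCCCCCCCc1cc(O)cc(OCc2ccccc2)c1 | intermediate
14 | methyl 17-[3-(benzyloxy)-5-hydroxyphenyl]-2-diazo-3-oxoheptadecanoate | COC(=O)C(=[N+]=[N-])C(=O)CCCCCCCCCCCCCCc1cc(O)cc(OCc2ccccc2)c1 | intermediate
15 | racemic 20-membered macrocyclic methyl α-aryloxy β-keto ester: C1B(H)(CO2Me) bonded to the ring A oxygen on C1A and to the C6B ketone, C6B joined to C5A through (CH2)14, benzyloxy on C3A | COC(=O)C1Oc2cc(OCc3ccccc3)cc(c2)CCCCCCCCCCCCCCC1=O | intermediate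
16 | dimethyl 1,3-acetonedicarboxylate (dimethyl 3-oxopentanedioate) | COC(=O)CC(=O)CC(=O)OC | starting material
17 | Knoevenagel adduct: C2 of the 3-oxopentanedioate joined by a C=C bond to the former ketone carbon C6B of 15, ester on C1B intact (racemic, alkene geometry undefined) | COC(=O)CC(=O)C(C(=O)OC)=C1CCCCCCCCCCCCCCc2cc(OCc3ccccc3)cc(c2)OC1C(=O)OC | intermediate
18 | ring B 3,5-bis(methoxycarbonyl) derivative of the target, ring A benzyl ether (methoxycarbonyl on C3B and C5B, hydroxyl on C2B and C4B) | COC(=O)c1c(O)c(C(=O)OC)c(O)c2Oc3cc(OCc4ccccc4)cc(c3)CCCCCCCCCCCCCCc12 | intermediate
19 | ring B 3,5-dicarboxylic acid of the target, ring A benzyl ether | OC(=O)c1c(O)c(C(=O)O)c(O)c2Oc3cc(OCc4ccccc4)cc(c3)CCCCCCCCCCCCCCc12 | intermediate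
20 | ring A benzyl ether of the target (benzyloxy on C3A, free hydroxyls on C2B and C4B) | c1c(O)cc(O)c2Oc3cc(OCc4ccccc4)cc(c3)CCCCCCCCCCCCCCc12 | intermediate
21 | CNP0173380.0: 20-membered diaryl ether cyclophane, ring A hydroxyl on C3A, ring B hydroxyls on C2B and C4B, (CH2)14 bridge from C5A to C6B | Oc1cc2cc(c1)Oc1c(O)cc(O)cc1CCCCCCCCCCCCCC2 | target

## Step count and least certain steps

Total step count: 13. Longest linear sequence: 11 steps (steps 1, 2 and 5 to 13 from lactone 1; equally steps 3 to 13 from bromoresorcinol 4).

**Step 11 (key step).** The most likely failures are retro-Claisen opening of the macrocycle by methoxide, or no Knoevenagel reaction at all because the C6B ketone is hindered and largely enolised, so that only self-condensation of 16 takes place. The fallback sets out from 15 and replaces the condensation by a cross-coupling and Claisen sequence.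
- NaH and PhNTf2 in THF should give the enol triflate F1, with the triflate oxygen cis to the ester as set by the chelated sodium enolate.
- Stille coupling with allyltributylstannane (Pd(PPh3)4, LiCl, THF, reflux) should give the allyl dienoate F2.
- Tsuji–Wacker oxidation (PdCl2 cat., CuCl, O2, DMF/H2O) should give the methyl ketone F3.
- NaOMe in MeOH should then close ring B by Claisen attack of the methyl ketone enolate (C3B) on the ester carbon (C2B) and tautomerisation.

This sequence comes back to the route at 20, with no carboxyl groups to remove.

**Step 10.** The most likely failures are insertion of the carbenoid into a C–H bond of its own chain, which closes a five-membered ring, or intermolecular O–H insertion leading to oligomerisation. The fallback sets out from 12 and closes the ring by displacement instead of insertion.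
- The sodium enolate (NaH, THF, 0 °C) is chlorinated with N-chlorosuccinimide to the α-chloro keto ester F4; under these conditions the enolate should react far faster than the arene.
- HCl in MeOH removes the acetal to give the chloro phenol F5.
- Cs2CO3 in DMF at 60 °C under syringe-pump dilution should effect intramolecular SN2 etherification at the α-carbon.

This comes back to the route at 15.

**Step 12.** The most likely failures are incomplete hydrolysis of two esters that are each flanked by two ortho substituents, and oxidative degradation of the electron-rich ring in hot alkali. The fallback sets out from 15 and changes the ester so that hydroxide is not needed.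
- The annulation is run with di-tert-butyl 3-oxopentanedioate (CC(C)(C)OC(=O)CC(=O)CC(=O)OC(C)(C)C; KOt-Bu, t-BuOH/THF, reflux) to give the di-tert-butyl diester F6.
- TFA in CH2Cl2 at rt, then warming in DMF, should cleave both esters and decarboxylate.

This comes back to the route at 20.

**Step 5.** The most likely failures are incomplete zinc insertion into the long-chain iodide, protonation or homocoupling of the organozinc, and sluggish oxidative addition into the electron-rich bromide. The fallback sets out from 3 and 6 and couples them directly by nickel-catalysed reductive cross-electrophile coupling (NiI2, 4,4'-di-tert-butyl-2,2'-bipyridine, Zn, NaI, DMA, 60 °C), with no preformed organometallic. It comes back to the route at 8 and makes no compound outside the list (F0).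

## Further compounds

F1 | step 11 | enol triflate of 15: macrocyclic methyl 2-aryloxy-3-(trifluoromethylsulfonyloxy)alk-2-enoate, triflate oxygen cis to the ester | COC(=O)/C1=C(\OS(=O)(=O)C(F)(F)F)CCCCCCCCCCCCCCc2cc(OCc3ccccc3)cc(c2)O1
F2 | step 11 | macrocyclic methyl 2-aryloxy-3-allylalk-2-enoate, allyl group on C6B cis to the ester | COC(=O)/C1=C(\CC=C)CCCCCCCCCCCCCCc2cc(OCc3ccccc3)cc(c2)O1
F3 | step 11 | macrocyclic methyl 2-aryloxy-3-(2-oxopropyl)alk-2-enoate, 2-oxopropyl group on C6B cis to the ester | COC(=O)/C1=C(\CC(C)=O)CCCCCCCCCCCCCCc2cc(OCc3ccccc3)cc(c2)O1
F4 | step 10 | methyl 17-[3-(benzyloxy)-5-(methoxymethoxy)phenyl]-2-chloro-3-oxoheptadecanoate (racemic) | COC(=O)C(Cl)C(=O)CCCCCCCCCCCCCCc1cc(OCOC)cc(OCc2ccccc2)c1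
F5 | step 10 | methyl 17-[3-(benzyloxy)-5-hydroxyphenyl]-2-chloro-3-oxoheptadecanoate (racemic) | COC(=O)C(Cl)C(=O)CCCCCCCCCCCCCCc1cc(O)cc(OCc2ccccc2)c1
F6 | step 12 | ring B 3,5-bis(tert-butoxycarbonyl) derivative of the target, ring A benzyl ether | CC(C)(C)OC(=O)c1c(O)c(C(=O)OC(C)(C)C)c(O)c2Oc3cc(OCc4ccccc4)cc(c3)CCCCCCCCCCCCCCc12
F0 | step 5 | none | none
A1 | alternative 1 | 3-chloro-5-[14-(2-hydroxy-3,5-dimethoxyphenyl)tetradecyl]cyclohex-2-en-1-one (racemic) | O=C1C=C(Cl)CC(C1)CCCCCCCCCCCCCCc1cc(OC)cc(OC)c1O
A2 | alternative 1 | macrocyclic 3-aryloxy-5-alkylcyclohex-2-enone, ring B dimethyl ether (racemic) | O=C1C=C2CC(C1)CCCCCCCCCCCCCCc1cc(OC)cc(OC)c1O2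
A3 | alternative 2 | methyl (E)-17-[3-(benzyloxy)-5-(2-oxopropoxy)phenyl]heptadec-2-enoate | CC(=O)COc1cc(OCc2ccccc2)cc(c1)CCCCCCCCCCCCCC/C=C/C(=O)OC
A4 | alternative 2 | macrocyclic 4-aryloxy-5-alkylcyclohexane-1,3-dione, ring A benzyl ether (diastereomer mixture) | O=C1CC(=O)CC3CCCCCCCCCCCCCCc2cc(OCc4ccccc4)cc(c2)OC13
A5 | alternative 3 | 3-[14-(2-ethynyloxy-3,5-dimethoxyphenyl)tetradecyl]cyclobut-2-en-1-one | C#COc1c(OC)cc(OC)cc1CCCCCCCCCCCCCCC1=CC(=O)C1
A6 | alternative 3 | ring B di-O-methyl ether of the target | Oc1cc2cc(c1)Oc1c(OC)cc(OC)cc1CCCCCCCCCCCCCC2
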